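**The problem**

The target 36 is a germacranolide. Its ten-membered carbocycle is numbered here C1 (CHOH), C2 (CH2), C3 (CHOAc), C4=C5 (Z, methyl on C4), C6 (lactone O–CH), C7 (lactone CH), C8 (CH–O-tigloyl) and C9=C10 (E, methyl on C10). It is trans-fused at C6/C7 to an α-methylene-γ-butyrolactone (C11 carries the exocyclic methylene C13, C12 is the carbonyl). A synthesis has to close a medium ring, for which end-to-end cyclisation of a chain is poor, and has to deliver the ring-trans C9=C10 alkene, which must come from a stereospecific, kinetically controlled step. Of the five stereocentres (1S,3S,6R,7S,8R) only C7 can be taken from the chiral pool. C7 can control its neighbours C6 and C8, whereas C1 and C3 are remote and can be reached only through a cyclic transition state or by reagent control. The α-methylene lactone (a Michael acceptor), the allylic acetate and tiglate (prone to ionisation and acyl shift) and the free allylic C1 hydroxyl tolerate neither strong base nor hydride, so they must appear in the last steps, and the oxygens on C1, C3 and C8 must be told apart. The feature that opens the route is that C3–C8, with the C4 methyl, the Z C4=C5 alkene and the three-carbon branch on C7, is the carbon skeleton of carvone, and that C1=C2–C3–C8–C9=C10 is a 1,5-diene across the ring bond C3–C8. A vinyl group on C3 and a propenyl group on C8 of a carvone-derived cyclohexenol are therefore set up for a [3,3] shift that turns the six-membered ring into the ten-membered one with the Z alkene locked in place. Carvone offers no direct handle on C6, which is γ to its carbonyl; this is met by starting from (R)-carvone 1, oxygenating its α′-carbon (the future C6) and then moving the carbonyl from C5 to C3.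

**Retrosynthesis**

Endgame (36 ← 35 ← 34 ← 31). The C1 hydroxyl is kept as its 4-methoxybenzyl ether until the last step (35), and the C3 acetate is placed just before that (34). The lactone is cut at the oxidation level of C12 and at the O–C6 bond, back to the 2-methylene-1,4-diol unit of triol 31. Carrying an acrylate or the lactone itself through organometallic, hydrazine and amide-base steps would not work, whereas a silyl-protected allylic alcohol survives all of them. The forward reaction must oxidise the primary allylic alcohol of 31 in the presence of the secondary C3 alcohol and close the trans-fused five-membered ring.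

C8–O and C9=C10 (31 ← 30 ← 29 ← 28 ← 27 ← 26 ← 25). The unit C8(O)–C9=C10 is traced back to the C8=C9 alkene of dienone 25 with a hydrogen on C10. The (8S,9S)-oxirane 26 and a syn β-elimination (28 → 29) fix the C8 configuration and the E geometry in one stereospecific event. Selenium dioxide would oxidise without moving the alkene, and an anti opening would need attack from inside the ring. The C3 ketone is reduced (27) and silylated (28) in between because an acetate would not survive the amide base; the tiglate goes on afterwards (30). The forward sequence must epoxidise one face of one of three alkenes and remove H10 in preference to H7.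

Ring expansion (25 ← 22). The C1–C10 bond is cut and the C3–C8 bond restored, so the ten-membered dienone 25 becomes the 1,2-dialkenylcyclohexenol 22. No other cut removes the medium ring, two stereocentres (C1, C10) and the E alkene at once while leaving the Z C4=C5 alkene inside a six-membered ring, where it cannot isomerise. The precursor is a cyclohexene with four contiguous substituted carbons. The forward step must go through a single chair transition state and the enolate must keep its β-ether.

Tertiary carbinol (22 ← 14 + 19). The C2–C3 bond is cut to ketone 14 and the Z-2-alkoxyvinyl bromide 19. A 1,2-addition is the only direct way to a tertiary allylic alcohol carrying a heteroatom-substituted vinyl group, and the two partners are of very unequal size, which keeps the costly material linear only from 14. The addition has to occur anti to the propenyl group on C8 and without enolising the doubly activated C8–H.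

C8 alkenyl group (14 ← 13 ← 10 + 11). The C8–C9 bond is cut to the enolate of enone 10 and allyl bromide 11; the allyl group is then moved into the E-propenyl position. Direct α-alkenylation would be shorter but less certain in its trans selectivity (it is kept as a fallback), whereas trans-allylation of carvone-type enolates is established. The isomerisation must stop at the β,γ-unsaturated ketone.

Oxygenated carvone (10 ← 9 ← 7 ← 6 ← 4 ← 2 ← 1). The enone 10 is a carvone of the (S) series with oxygen on C6 and C12. Its C6–O bond cannot be made by γ-oxidation of (S)-carvone without risking the alkene position, so the carbonyl is traced back through a Wharton transposition (7 → 9, then oxidation) to the α′-silyloxy enone 6. Compound 6 arises from 10-hydroxycarvone 4 by Rubottom oxidation, and 4 from (R)-carvone 1 through the allylic chloride 2. Every step acts on a rigid six-membered ring, where the C7 branch directs the new C6 oxygen trans.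

Enol ether (19 ← 17 ← 15 + 16). The vinyl bromide is cut to 4-methoxybenzyl vinyl ether 17 (bromination and dehydrobromination), and 17 to 4-methoxybenzyl alcohol 15 and ethyl vinyl ether 16 by vinyl exchange.

**Roads not taken**

Alternative 1: The cut is both C–O bonds at C6 and C3, back to the macrocyclic triene acid A1 with a conjugated Z,Z-diene C3=C4–C5=C6.
- Forward step: Pd(OAc)2 with benzoquinone in acetic acid would add the C12 carboxylate to C6 of the diene bound to divalent palladium and pass acetate to C3 of the resulting allyl complex, giving A2, one desilylation from the target.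
- Merits: lactone, acetate, two stereocentres and the position of the C4=C5 alkene arise in one late operation, which suits their sensitivity. In this respect it is better than the chosen plan, which spends steps 14, 15 and 18–20 on the same functions.
- Weak points: the ten-membered ring of A1, with three alkenes and the C1, C7 and C8 centres, still has to be built, and this cut does nothing for it. The allyl complex must collapse to the Z alkene. The C3/C6 relationship depends on whether acetate arrives from the metal or from outside. The C9=C10 alkene and the allylic tiglate are further sites for palladium.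
- Comparison: the chosen plan sets against its longer endgame a ring construction of certain connectivity in which the Z alkene is inherited and not formed.

Alternative 2: The cut is the C4=C5 double bond, back to the eleven-membered α-methyl sulfone A3, itself closed by an easy thioether alkylation.
- Forward step: KOH on alumina with CBr2F2 would halogenate next to sulfur, close the episulfone and extrude SO2 to give the ten-membered diene A4.
- Merits: the ring closure is strain-free, strain appears only on loss of SO2, and two fragments of similar size are joined late. This convergence is a real advantage over the linear chosen route.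
- Weak points: the Z geometry of a trisubstituted alkene is not assured in a Ramberg–Bäcklund contraction. The α-sulfonyl carbanion at C4 has a β-silyloxy group at C3 that can be expelled. A4 still needs oxidation of C12, lactonisation, two acylations and the removal of five protecting groups. All five stereocentres must be set in open-chain fragments.
- Comparison: the chosen plan answers with a Z alkene that cannot be formed wrongly and with two stereocentres set by the ring-forming step itself.

Alternative 3: The cut is the C3–C4 bond, back to the seco aldehyde A5, which already carries the lactone, the tiglate, four stereocentres and a Z alkenyl iodide.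
- Forward step: catalytic CrCl2 and NiCl2 with Cp2ZrCl2, regenerated at the cathode, would convert the iodide by way of zerovalent nickel into an alkenyl species of trivalent chromium that adds to the aldehyde and closes the ring to A6; acetylation and desilylation finish the synthesis.
- Merits: this is the most convergent road. The reagent tolerates the α-methylene lactone and the esters, the alkene geometry comes from the iodide, and the endgame is two steps. In all this it is superior to the chosen plan.
- Weak points: a ten-membered ring is closed from a chain under dilution. The C3 configuration is left to the macrocyclic transition state. The β-silyloxy aldehyde of A5 can eliminate. A5 requires a long linear synthesis in which the E C9=C10 alkene and four stereocentres are made one by one.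
- Comparison: the chosen plan cannot match the short endgame. It offers instead a unimolecular ring formation without dilution from a precursor ten steps from a terpene, and a reagent-controlled C3 reduction.

Key step: step 12

Assumption: the L-fructose-derived (ent-)Shi ketone, (R)-2-methyl-CBS-oxazaborolidine and the reagents named under Conditions are taken as commercial. TBS stands for tert-butyldimethylsilyl, PMB for 4-methoxybenzyl; names of ten-membered compounds use the atom numbers defined in "The problem", with the SMILES in the list as the reference for configuration.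

**Route**

Step 1
Reactants: 1 (R)-(−)-carvone
Product: 2 (5R)-5-(3-chloroprop-1-en-2-yl)-2-methylcyclohex-2-en-1-one
Conditions: Ca(OCl)2, CO2 (s), CH2Cl2/H2O, 0 °C
Reagents that add atoms: calcium hypochlorite [Ca+2].[O-]Cl.[O-]Cl
Why: Ene-type allylic chlorination by hypochlorous acid made in situ; only the electron-rich 1,1-disubstituted alkene reacts and the conjugated ring alkene and the stereocentre are untouched.

Step 2
Reactants: 2
Product: 4 (5R)-5-(3-hydroxyprop-1-en-2-yl)-2-methylcyclohex-2-en-1-one, via acetate 3 (not isolated)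
Conditions: KOAc, Bu4NI (cat.), DMF, 60 °C; then K2CO3 (cat.), MeOH, rt
Reagents that add atoms: potassium acetate CC(=O)[O-].[K+]
Why: SN2 displacement of the primary allylic chloride by acetate, then methanolysis of the ester in the same flask; catalytic carbonate should not disturb the enone.

Step 3
Reactants: 4
Product: 6 (5S,6S)-6-(TBSO)-5-[3-(TBSO)prop-1-en-2-yl]-2-methylcyclohex-2-en-1-one, via bis-silyl dienol ether 5 (not isolated)
Conditions: TBSOTf, Et3N, CH2Cl2, 0 °C; then mCPBA, hexane/CH2Cl2, −15 °C
Reagents that add atoms: tert-butyldimethylsilyl triflate CC(C)(C)[Si](C)(C)OS(=O)(=O)C(F)(F)F; mCPBA OOC(=O)c1cccc(Cl)c1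
Why: Soft enolisation silylates the alcohol and gives the cross-conjugated 2-silyloxydiene by α′-deprotonation. Rubottom oxidation then epoxidises the silyl enol ether alkene anti to the adjacent side chain, and a 1,4-silyl shift leaves the α′-silyloxy ketone, so the new oxygen (future C6) should be trans to the branch.

Step 4
Reactants: 6
Product: 7 (1R,3S,4S,6R)-3-(TBSO)-4-[3-(TBSO)prop-1-en-2-yl]-1-methyl-7-oxabicyclo[4.1.0]heptan-2-one
Conditions: H2O2 (30% aq.), NaOH (cat.), MeOH, 0 °C
Reagents that add atoms: hydrogen peroxide OO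
Why: Weitz–Scheffer nucleophilic epoxidation of the enone, expected anti to the side chain as with carvone itself. Both oxirane centres are erased in steps 5 and 6, so their configuration does not matter.

Step 5
Reactants: 7
Product: 9 (1R,4R,5S)-4-(TBSO)-5-[3-(TBSO)prop-1-en-2-yl]-2-methylcyclohex-2-en-1-ol, via epoxy hydrazone 8 (not isolated)
Conditions: N2H4·H2O, AcOH (cat.), MeOH, 0 °C → rt
Reagents that add atoms: none
Why: Wharton transposition: the α,β-epoxy hydrazone opens to an alkenyldiazene that loses N2, which moves the alkene to C4=C5 and the oxygen to C3. The former α′-silyloxy carbon thereby becomes the γ-carbon C6.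

Step 6
Reactants: 9
Product: 10 (4R,5S)-4-(TBSO)-5-[3-(TBSO)prop-1-en-2-yl]-2-methylcyclohex-2-en-1-one
Conditions: MnO2, CH2Cl2, rt
Reagents that add atoms: none
Why: Selective oxidation of the secondary allylic alcohol to the enone; 10 is a carvone of the (S) series that already carries the C6 and C12 oxygens.

Step 7
Reactants: 10; 11 allyl bromide
Product: 13 (4R,5S,6R)-6-allyl-4-(TBSO)-5-[3-(TBSO)prop-1-en-2-yl]-2-methylcyclohex-2-en-1-one, via lithium enolate 12 (not isolated)
Conditions: LDA, THF, −78 °C; then 11, −78 → −20 °C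
Reagents that add atoms: none
Why: Kinetic α′-deprotonation and alkylation of the cross-conjugated enolate. The electrophile should enter anti to the adjacent C7 branch, as in the trans-allylation of carvone, which sets C8.

Step 8
Reactants: 13
Product: 14 (4R,5S,6R)-4-(TBSO)-5-[3-(TBSO)prop-1-en-2-yl]-2-methyl-6-[(E)-prop-1-en-1-yl]cyclohex-2-en-1-one
Conditions: Pd(dba)2 (2 mol%), P(tBu)3, iPrCOCl (cat.), toluene, 80 °C
Reagents that add atoms: none
Why: Alkene isomerisation by a palladium hydride formed in situ (insertion and β-hydride elimination) moves the terminal alkene by one position to the E-2-alkene. The bulky catalyst should leave 1,1-disubstituted and trisubstituted alkenes alone, and the reaction is stopped at full conversion to limit drift into conjugation.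

Step 9
Reactants: 15 4-methoxybenzyl alcohol; 16 ethyl vinyl ether
Product: 17 4-methoxybenzyl vinyl ether
Conditions: Hg(OAc)2 (cat.), 16 as solvent, reflux
Reagents that add atoms: none
Why: Hg(OAc)2-catalysed vinyl exchange (transetherification) driven by the excess of ethyl vinyl ether.

Step 10
Reactants: 17
Product: 19 (Z)-1-bromo-2-(4-methoxybenzyloxy)ethene, via dibromide 18 (not isolated)
Conditions: Br2, CH2Cl2, −78 °C; then iPr2NEt, −78 → 40 °C
Reagents that add atoms: bromine BrBr
Why: Bromine addition to the enol ether followed by dehydrobromination of the α-bromo ether. The 2-bromovinyl ether should form mainly as the Z isomer, as usual for 1-alkoxy-2-haloethenes, and the E isomer is removed by chromatography.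

Step 11
Reactants: 19; 14
Product: 22 (1S,4R,5S,6R)-4-(TBSO)-5-[3-(TBSO)prop-1-en-2-yl]-1-[(Z)-2-(PMBO)ethenyl]-2-methyl-6-[(E)-prop-1-en-1-yl]cyclohex-2-en-1-ol, via vinyllithium 20 (not isolated), via organocerium reagent 21 (not isolated)
Conditions: 19, nBuLi, Et2O, −78 °C; CeCl3, THF, −78 °C; then 14, −78 °C
Reagents that add atoms: none
Why: Bromine–lithium exchange gives the configurationally stable Z-2-alkoxyvinyllithium, and the derived organocerium reagent adds 1,2 to the enolisable β,γ-unsaturated ketone without deprotonating C8. Equatorial entry anti to the adjacent propenyl group should place the new alkenyl group trans to it and set the tertiary C3 carbinol.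

Step 12
Reactants: 22
Product: 25 (1S,6R,7S,10R,4Z,8E)-1-(PMBO)-6-(TBSO)-7-[3-(TBSO)prop-1-en-2-yl]-4,10-dimethylcyclodeca-4,8-dien-3-one, via potassium alkoxide 23 (not isolated), via potassium dienolate 24 (not isolated)
Conditions: KH, 18-crown-6, THF, 0 °C → rt; then AcOH, THF, −78 °C
Reagents that add atoms: none
Why: Anionic oxy-Cope rearrangement: alkoxide 23 undergoes a [3,3] sigmatropic shift through C1=C2–C3–C8–C9=C10 that forms C1–C10 and cleaves C3–C8 to dienolate 24, which is protonated at C2. The closest known reaction type is the ring expansion of trans-1,2-dialkenylcyclohexanols to E-cyclodec-5-enones. The ten-membered ring arises by four-atom ring expansion of the cyclohexene and not by end-to-end cyclisation, so no dilution is needed and the C4=C5 alkene stays Z. In the reactive half-chair the alkenyl groups on C3 and C8 and the branches on C6 and C7 are all equatorial; this fixes the sign of the C2–C3–C8–C9 torsion and hence one chair transition state, so C7 decides which alkene faces meet. The new C10 centre (R) follows from the E-propenyl geometry, which puts the methyl group equatorial, and the new C1 centre (S) from the Z enol ether geometry, which puts the ether oxygen axial. The equatorial C3–C4 and C8–C7 bonds give the E C8=C9 alkene. The step needs chair over boat selectivity, which the trans-diequatorial alkenyl groups secure, and it needs the enolate to keep its β-ether, for which the low temperature and the cold acidic quench are chosen.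

Step 13
Reactants: 25
Product: 26 (1S,6R,7R,8S,9S,10S,4Z)-8,9-epoxy-1-(PMBO)-6-(TBSO)-7-[3-(TBSO)prop-1-en-2-yl]-4,10-dimethylcyclodec-4-en-3-one
Conditions: ent-Shi ketone (L-fructose-derived, 30 mol%), Oxone (2KHSO5·KHSO4·K2SO4), K2CO3, Bu4NHSO4 (cat.), MeCN/CH2(OMe)2/aq. Na2B4O7 buffer, 0 °C
Reagents that add atoms: potassium peroxymonosulfate [K+].[O-]S(=O)(=O)OO
Why: Shi epoxidation: the chiral dioxirane epoxidises E-1,2-disubstituted alkenes through a spiro transition state, and the L-fructose-derived ketone should give the (S,S)-oxirane. The enone alkene is too electron-poor and the 1,1-disubstituted alkene with its allylic silyl ether reacts more slowly. The face chosen by the catalyst is the one flanked by H7 and H10 when the C7 branch and the C10 methyl lie in the alkene plane, which is also the face not covered by the ring, so reagent and substrate control should agree.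

Step 14
Reactants: 26
Product: 27 (1S,3S,6R,7R,8S,9S,10S,4Z)-8,9-epoxy-1-(PMBO)-6-(TBSO)-7-[3-(TBSO)prop-1-en-2-yl]-4,10-dimethylcyclodec-4-en-3-ol
Conditions: (R)-2-methyl-CBS-oxazaborolidine (20 mol%), catecholborane, toluene, −78 °C
Reagents that add atoms: none
Why: Corey–Bakshi–Shibata reduction: the α-methylalkenyl side of the ketone acts as the large group and the C2 methylene as the small one, so the (R)-catalyst should deliver hydride to give the (3S)-allylic alcohol. Only 1,2-reduction is expected and the oxirane is inert at −78 °C.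

Step 15
Reactants: 27
Product: 28 (1S,3S,6R,7R,8S,9S,10S,4Z)-8,9-epoxy-1-(PMBO)-3,6-bis(TBSO)-7-[3-(TBSO)prop-1-en-2-yl]-4,10-dimethylcyclodec-4-ene
Conditions: TBSCl, imidazole, DMF, rt
Reagents that add atoms: tert-butyldimethylsilyl chloride CC(C)(C)[Si](C)(C)Cl
Why: Standard silylation under conditions that do not open the oxirane; the C3 oxygen is masked as a base-stable ether because an acetate would not survive step 16.

Step 16
Reactants: 28
Product: 29 (1S,3S,6R,7R,8R,4Z,9E)-1-(PMBO)-3,6-bis(TBSO)-7-[3-(TBSO)prop-1-en-2-yl]-4,10-dimethylcyclodeca-4,9-dien-8-ol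
Conditions: Et2AlCl, LiTMP (gives Et2Al(TMP)), toluene, 0 °C
Reagents that add atoms: none
Why: Aluminium amide-mediated isomerisation of an epoxide to an allylic alcohol by syn β-elimination through a cyclic transition state, as known for trans-cyclododecene oxide, which gives the E-allylic alcohol. Removal of H10 syn to the C9–O bond of the (8S,9S)-oxirane is stereospecific: the C10 methyl eclipses C8, so the new C9=C10 alkene is E and C8 keeps its oxygen in the (8R) configuration of the target. Aluminium held between the oxirane and the C1 benzylic ether oxygen, together with shielding of H7 by the C7 branch and the C6 silyl ether, should direct the base to H10.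

Step 17
Reactants: 29
Product: 30 (1S,3S,6R,7R,8R,4Z,9E)-1-(PMBO)-3,6-bis(TBSO)-7-[3-(TBSO)prop-1-en-2-yl]-4,10-dimethylcyclodeca-4,9-dien-8-yl (E)-2-methylbut-2-enoate
Conditions: tigloyl chloride, pyridine, DMAP (cat.), CH2Cl2, 0 °C → rt
Reagents that add atoms: tigloyl chloride C/C=C(\C)C(Cl)=O
Why: DMAP-catalysed acylation of the only free hydroxyl group; pyridine is used instead of a trialkylamine to avoid vinylketene formation and deconjugation of the acyl group.

Step 18
Reactants: 30
Product: 31 (1S,3S,6R,7S,8R,4Z,9E)-3,6-dihydroxy-7-(3-hydroxyprop-1-en-2-yl)-1-(PMBO)-4,10-dimethylcyclodeca-4,9-dien-8-yl (E)-2-methylbut-2-enoate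
Conditions: HF·pyridine, pyridine, THF, 0 °C → rt
Reagents that add atoms: none
Why: Fluoride cleaves the three silyl ethers under buffered acidic conditions in which the ester should not migrate and the 4-methoxybenzyl ether is stable.

Step 19
Reactants: 31
Product: 34 (1S,3S,6R,7S,8R,4Z,9E)-3-hydroxy-1-(PMBO)-8-tigloyloxygermacra-4,9,11(13)-trien-12,6-olide, via hydroxy enal 32 (not isolated), via lactol 33 (not isolated)
Conditions: TEMPO (cat.), PhI(OAc)2, CH2Cl2, rt
Reagents that add atoms: none
Why: Oxoammonium oxidation is selective for the primary allylic alcohol. The enal is trapped by the C6 hydroxyl as the five-membered lactol, which is oxidised on to the trans-fused α-methylene-γ-butyrolactone (oxidative lactonisation of a 2-methylene-1,4-diol); the secondary C3 alcohol should react far more slowly.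

Step 20
Reactants: 34
Product: 35 (1S,3S,6R,7S,8R,4Z,9E)-3-acetoxy-1-(PMBO)-8-tigloyloxygermacra-4,9,11(13)-trien-12,6-olide
Conditions: Ac2O, pyridine, DMAP (cat.), CH2Cl2, 0 °C
Reagents that add atoms: acetic anhydride CC(=O)OC(C)=O
Why: Acetylation of the only free hydroxyl group, that on C3.

Step 21
Reactants: 35
Product: 36 (1S,3S,6R,7S,8R,4Z,9E)-3-acetoxy-1-hydroxy-8-tigloyloxygermacra-4,9,11(13)-trien-12,6-olide (CNP0319825.6)
Conditions: DDQ, CH2Cl2/pH 7 buffer, 0 °C
Reagents that add atoms: none
Why: Oxidative cleavage of the 4-methoxybenzyl ether through its benzylic oxocarbenium ion frees the C1 hydroxyl; the esters, the lactone and the alkenes are inert to DDQ under buffered conditions.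

**Compound list**

1 | (R)-(−)-carvone | CC1=CC[C@H](CC1=O)C(C)=C | starting material
2 | (5R)-5-(3-chloroprop-1-en-2-yl)-2-methylcyclohex-2-en-1-one | CC1=CC[C@H](CC1=O)C(CCl)=C | intermediate
3 | 2-[(1R)-4-methyl-5-oxocyclohex-3-en-1-yl]prop-2-en-1-yl acetate (not isolated) | CC1=CC[C@H](CC1=O)C(COC(C)=O)=C | intermediate
4 | (5R)-5-(3-hydroxyprop-1-en-2-yl)-2-methylcyclohex-2-en-1-one | CC1=CC[C@H](CC1=O)C(CO)=C | intermediate
5 | (3R)-1-(TBSO)-3-[3-(TBSO)prop-1-en-2-yl]-6-methylcyclohexa-1,5-diene (not isolated) | CC1=CC[C@H](C=C1O[Si](C)(C)C(C)(C)C)C(CO[Si](C)(C)C(C)(C)C)=C | intermediate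
6 | (5S,6S)-6-(TBSO)-5-[3-(TBSO)prop-1-en-2-yl]-2-methylcyclohex-2-en-1-one | CC1=CC[C@H]([C@H](O[Si](C)(C)C(C)(C)C)C1=O)C(CO[Si](C)(C)C(C)(C)C)=C | intermediate
7 | (1R,3S,4S,6R)-3-(TBSO)-4-[3-(TBSO)prop-1-en-2-yl]-1-methyl-7-oxabicyclo[4.1.0]heptan-2-one | C[C@@]12O[C@@H]1C[C@H]([C@H](O[Si](C)(C)C(C)(C)C)C2=O)C(CO[Si](C)(C)C(C)(C)C)=C | intermediate
8 | hydrazone of 7, C=N geometry not defined (not isolated) | C[C@@]12O[C@@H]1C[C@H]([C@H](O[Si](C)(C)C(C)(C)C)C2=NN)C(CO[Si](C)(C)C(C)(C)C)=C | intermediate
9 | (1R,4R,5S)-4-(TBSO)-5-[3-(TBSO)prop-1-en-2-yl]-2-methylcyclohex-2-en-1-ol | CC1=C[C@@H](O[Si](C)(C)C(C)(C)C)[C@@H](C[C@H]1O)C(CO[Si](C)(C)C(C)(C)C)=C | intermediate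
10 | (4R,5S)-4-(TBSO)-5-[3-(TBSO)prop-1-en-2-yl]-2-methylcyclohex-2-en-1-one | CC1=C[C@@H](O[Si](C)(C)C(C)(C)C)[C@@H](CC1=O)C(CO[Si](C)(C)C(C)(C)C)=C | intermediate
11 | allyl bromide | C=CCBr | starting material
12 | lithium enolate of 10 (not isolated) | [Li+].[O-]C1=C[C@@H](C(CO[Si](C)(C)C(C)(C)C)=C)[C@H](O[Si](C)(C)C(C)(C)C)C=C1C | intermediate
13 | (4R,5S,6R)-6-allyl-4-(TBSO)-5-[3-(TBSO)prop-1-en-2-yl]-2-methylcyclohex-2-en-1-one | CC1=C[C@@H](O[Si](C)(C)C(C)(C)C)[C@@H]([C@@H](CC=C)C1=O)C(CO[Si](C)(C)C(C)(C)C)=C | intermediate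
14 | (4R,5S,6R)-4-(TBSO)-5-[3-(TBSO)prop-1-en-2-yl]-2-methyl-6-[(E)-prop-1-en-1-yl]cyclohex-2-en-1-one | CC1=C[C@@H](O[Si](C)(C)C(C)(C)C)[C@@H]([C@@H](/C=C/C)C1=O)C(CO[Si](C)(C)C(C)(C)C)=C | intermediate
15 | 4-methoxybenzyl alcohol | COc1ccc(CO)cc1 | starting material
16 | ethyl vinyl ether | C=COCC | starting material
17 | 4-methoxybenzyl vinyl ether | C=COCc1ccc(OC)cc1 | intermediate
18 | 1,2-dibromo-1-(4-methoxybenzyloxy)ethane, racemic (not isolated) | BrCC(Br)OCc1ccc(OC)cc1 | intermediate
19 | (Z)-1-bromo-2-(4-methoxybenzyloxy)ethene | Br/C=C\OCc1ccc(OC)cc1 | intermediate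
20 | (Z)-2-(4-methoxybenzyloxy)ethenyllithium (not isolated) | [Li]/C=C\OCc1ccc(OC)cc1 | intermediate
21 | dichloro[(Z)-2-(4-methoxybenzyloxy)ethenyl]cerium (not isolated) | Cl[Ce](Cl)/C=C\OCc1ccc(OC)cc1 | intermediate
22 | (1S,4R,5S,6R)-4-(TBSO)-5-[3-(TBSO)prop-1-en-2-yl]-1-[(Z)-2-(PMBO)ethenyl]-2-methyl-6-[(E)-prop-1-en-1-yl]cyclohex-2-en-1-ol | O[C@@]1(/C=C\OCc2ccc(OC)cc2)C(C)=C[C@@H](O[Si](C)(C)C(C)(C)C)[C@H](C(CO[Si](C)(C)C(C)(C)C)=C)[C@H]1/C=C/C | intermediate
23 | potassium alkoxide of 22 (not isolated) | [K+].[O-][C@@]1(/C=C\OCc2ccc(OC)cc2)C(C)=C[C@@H](O[Si](C)(C)C(C)(C)C)[C@H](C(CO[Si](C)(C)C(C)(C)C)=C)[C@H]1/C=C/C | intermediate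
24 | potassium 2,3-dienolate of 25 (not isolated) | [K+].[O-]/C1=C\[C@H](OCc2ccc(OC)cc2)[C@H](C)/C=C/[C@@H](C(CO[Si](C)(C)C(C)(C)C)=C)[C@H](O[Si](C)(C)C(C)(C)C)/C=C1/C | intermediate
25 | (1S,6R,7S,10R,4Z,8E)-1-(PMBO)-6-(TBSO)-7-[3-(TBSO)prop-1-en-2-yl]-4,10-dimethylcyclodeca-4,8-dien-3-one | O=C1C[C@H](OCc2ccc(OC)cc2)[C@H](C)/C=C/[C@@H](C(CO[Si](C)(C)C(C)(C)C)=C)[C@H](O[Si](C)(C)C(C)(C)C)/C=C1/C | intermediate
26 | (1S,6R,7R,8S,9S,10S,4Z)-8,9-epoxy-1-(PMBO)-6-(TBSO)-7-[3-(TBSO)prop-1-en-2-yl]-4,10-dimethylcyclodec-4-en-3-one | O=C1C[C@H](OCc2ccc(OC)cc2)[C@H](C)[C@@H]3O[C@H]3[C@@H](C(CO[Si](C)(C)C(C)(C)C)=C)[C@H](O[Si](C)(C)C(C)(C)C)/C=C1/C | intermediate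
27 | (1S,3S,6R,7R,8S,9S,10S,4Z)-8,9-epoxy-1-(PMBO)-6-(TBSO)-7-[3-(TBSO)prop-1-en-2-yl]-4,10-dimethylcyclodec-4-en-3-ol | O[C@H]1C[C@H](OCc2ccc(OC)cc2)[C@H](C)[C@@H]3O[C@H]3[C@@H](C(CO[Si](C)(C)C(C)(C)C)=C)[C@H](O[Si](C)(C)C(C)(C)C)/C=C1/C | intermediate
28 | (1S,3S,6R,7R,8S,9S,10S,4Z)-8,9-epoxy-1-(PMBO)-3,6-bis(TBSO)-7-[3-(TBSO)prop-1-en-2-yl]-4,10-dimethylcyclodec-4-ene | CC(C)(C)[Si](C)(C)O[C@H]1C[C@H](OCc2ccc(OC)cc2)[C@H](C)[C@@H]3O[C@H]3[C@@H](C(CO[Si](C)(C)C(C)(C)C)=C)[C@H](O[Si](C)(C)C(C)(C)C)/C=C1/C | intermediate
29 | (1S,3S,6R,7R,8R,4Z,9E)-1-(PMBO)-3,6-bis(TBSO)-7-[3-(TBSO)prop-1-en-2-yl]-4,10-dimethylcyclodeca-4,9-dien-8-ol | CC(C)(C)[Si](C)(C)O[C@H]1C[C@H](OCc2ccc(OC)cc2)/C(C)=C/[C@@H](O)[C@@H](C(CO[Si](C)(C)C(C)(C)C)=C)[C@H](O[Si](C)(C)C(C)(C)C)/C=C1/C | intermediate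
30 | (1S,3S,6R,7R,8R,4Z,9E)-1-(PMBO)-3,6-bis(TBSO)-7-[3-(TBSO)prop-1-en-2-yl]-4,10-dimethylcyclodeca-4,9-dien-8-yl (E)-2-methylbut-2-enoate | CC(C)(C)[Si](C)(C)O[C@H]1C[C@H](OCc2ccc(OC)cc2)/C(C)=C/[C@@H](OC(=O)/C(C)=C/C)[C@@H](C(CO[Si](C)(C)C(C)(C)C)=C)[C@H](O[Si](C)(C)C(C)(C)C)/C=C1/C | intermediate
31 | (1S,3S,6R,7S,8R,4Z,9E)-3,6-dihydroxy-7-(3-hydroxyprop-1-en-2-yl)-1-(PMBO)-4,10-dimethylcyclodeca-4,9-dien-8-yl (E)-2-methylbut-2-enoate | O[C@H]1C[C@H](OCc2ccc(OC)cc2)/C(C)=C/[C@@H](OC(=O)/C(C)=C/C)[C@@H](C(CO)=C)[C@H](O)/C=C1/C | intermediate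
32 | C12 aldehyde of 31: 3,6-dihydroxy-7-(3-oxoprop-1-en-2-yl) compound (not isolated) | O[C@H]1C[C@H](OCc2ccc(OC)cc2)/C(C)=C/[C@@H](OC(=O)/C(C)=C/C)[C@@H](C(C=O)=C)[C@H](O)/C=C1/C | intermediate
33 | 6,12-lactol of 32, both anomers at C12 (not isolated) | C=C1C(O)O[C@@H]2/C=C(/C)[C@@H](O)C[C@H](OCc3ccc(OC)cc3)/C(C)=C/[C@@H](OC(=O)/C(C)=C/C)[C@@H]12 | intermediate
34 | (1S,3S,6R,7S,8R,4Z,9E)-3-hydroxy-1-(PMBO)-8-tigloyloxygermacra-4,9,11(13)-trien-12,6-olide | C=C1C(=O)O[C@@H]2/C=C(/C)[C@@H](O)C[C@H](OCc3ccc(OC)cc3)/C(C)=C/[C@@H](OC(=O)/C(C)=C/C)[C@@H]12 | intermediate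
35 | (1S,3S,6R,7S,8R,4Z,9E)-3-acetoxy-1-(PMBO)-8-tigloyloxygermacra-4,9,11(13)-trien-12,6-olide | C=C1C(=O)O[C@@H]2/C=C(/C)[C@@H](OC(C)=O)C[C@H](OCc3ccc(OC)cc3)/C(C)=C/[C@@H](OC(=O)/C(C)=C/C)[C@@H]12 | intermediate
36 | (1S,3S,6R,7S,8R,4Z,9E)-3-acetoxy-1-hydroxy-8-tigloyloxygermacra-4,9,11(13)-trien-12,6-olide (CNP0319825.6) | C=C1C(=O)O[C@@H]2/C=C(/C)[C@@H](OC(C)=O)C[C@H](O)/C(C)=C/[C@@H](OC(=O)/C(C)=C/C)[C@@H]12 | target

**Step count and least certain steps**

Total step count: 21. Longest linear sequence: 19 steps (1 → 36 through steps 1–8 and 11–21); the enol ether branch (steps 9 and 10) joins at step 11.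

Step 12 (key step). The most likely failure is loss of the C1 ether by β-elimination from the potassium dienolate 24, which is an E1cB process under these conditions. The rearrangement may also be sluggish because the Z substituent must sit axial in the chair, which would let the boat pathway compete and erode C1. Fallback: the thermal siloxy-Cope variant, which passes through the same chair but never forms a free enolate. Carbinol 22 would be silylated (TMSCl, imidazole) to the trimethylsilyl ether F1 and heated (o-dichlorobenzene, about 200 °C, base-washed glass) to the ten-membered trimethylsilyl dienol ether F2. Methanolysis (K2CO3, MeOH, 0 °C) would return the route at 25.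

Step 16. The most likely failure is removal of H7 instead of H10. Both hydrogens can reach the oxirane oxygen from the same side and H7 is allylic, so the C7=C8 diene with oxygen on C9 may form. Fallback: make H10 the only acidic hydrogen by using C1 as a carbonyl group.
- From 28, DDQ would free the C1 alcohol F3.
- Dess–Martin periodinane followed by Et3N would give the C1 ketone, whose β,γ-epoxide opens by E1cB to the γ-hydroxy enone F4 with the C8 hydroxyl and the C9=C10 alkene (its geometry then rests on the ring conformation).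
- Tigloyl chloride and pyridine would give the tiglate F5.
- (R)-CBS reduction would give the (1S)-alcohol F6.
- 4-Methoxybenzyl trichloroacetimidate with La(OTf)3 would return the route at 30.

Step 13. The most likely failure is poor discrimination between the two faces of the E alkene, since its two rotamers expose opposite faces and the ring may override the catalyst. The wrong oxirane would lead in step 16 to the 8-epimer with a Z alkene. Competing epoxidation of C11=C13 is a second risk. Fallback: a singlet-oxygen ene reaction on 25, in which oxygen arrives at C8 and H10 leaves on the same face in one concerted step while C4=C5 is still protected as the enone.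
- O2, light and tetraphenylporphyrin (CH2Cl2, −20 °C) would give the C8 hydroperoxide F7.
- PPh3 would reduce it to the hydroxy dienone F8.
- Acylation would give the tiglate F9.
- (R)-CBS reduction would give the (3S)-alcohol F10.
- TBSCl and imidazole would return the route at 30.

Step 11. The most likely failure is poor facial selectivity, because axial attack on the cyclohexenone gives the cis-dialkenyl carbinol, which would rearrange through another transition state. Enolisation of the doubly activated C8–H is a second risk. Fallback: add reagent 21 to the allyl ketone 13 instead, whose sp3 side chain makes C8–H less acidic and presents a different steric bias, to give the allyl carbinol F11. Palladium hydride isomerisation (conditions of step 8) would then move the alkene and return the route at 22.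

Step 8. The most likely failure is over-isomerisation of the new alkene into conjugation with the ketone, or epimerisation at C8 through the enol, since C8–H is activated by both groups. Fallback: direct α-alkenylation of the enolate of 10 with (E)-1-bromopropene (LiHMDS, Pd2(dba)3, P(tBu)3, toluene), which forms the C8–C9 bond with the alkene already in place and returns the route at 14 without any new compound.

Step 14. The most likely failure is a mismatch in which the ring conformation overrides the catalyst and the (3R)-alcohol predominates. Fallback: substrate-controlled Luche reduction of 26 (NaBH4, CeCl3·7H2O, MeOH, −78 °C). If this gives the (3R)-alcohol F12, Mitsunobu inversion with 4-nitrobenzoic acid (PPh3, DIAD) would give the (3S)-4-nitrobenzoate F13, and methanolysis (K2CO3, MeOH) would return the route at 27.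

**Further compounds**

F1 | step 12 | trimethylsilyl ether of 22 | C[Si](C)(C)O[C@@]1(/C=C\OCc2ccc(OC)cc2)C(C)=C[C@@H](O[Si](C)(C)C(C)(C)C)[C@H](C(CO[Si](C)(C)C(C)(C)C)=C)[C@H]1/C=C/C
F2 | step 12 | trimethylsilyl 2,3-dienol ether of 25 | C[Si](C)(C)O/C1=C\[C@H](OCc2ccc(OC)cc2)[C@H](C)/C=C/[C@@H](C(CO[Si](C)(C)C(C)(C)C)=C)[C@H](O[Si](C)(C)C(C)(C)C)/C=C1/C
F3 | step 16 | C1 alcohol from 28 (8,9-epoxide, three TBS ethers) | CC(C)(C)[Si](C)(C)O[C@H]1C[C@H](O)[C@H](C)[C@@H]3O[C@H]3[C@@H](C(CO[Si](C)(C)C(C)(C)C)=C)[C@H](O[Si](C)(C)C(C)(C)C)/C=C1/C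
F4 | step 16 | (9E)-8-hydroxy-9-en-1-one (γ-hydroxy enone, three TBS ethers) | CC(C)(C)[Si](C)(C)O[C@H]1CC(=O)/C(C)=C/[C@@H](O)[C@@H](C(CO[Si](C)(C)C(C)(C)C)=C)[C@H](O[Si](C)(C)C(C)(C)C)/C=C1/C
F5 | step 16 | tiglate of F4 | CC(C)(C)[Si](C)(C)O[C@H]1CC(=O)/C(C)=C/[C@@H](OC(=O)/C(C)=C/C)[C@@H](C(CO[Si](C)(C)C(C)(C)C)=C)[C@H](O[Si](C)(C)C(C)(C)C)/C=C1/C
F6 | step 16 | (1S)-alcohol from F5 (30 without its 4-methoxybenzyl group) | CC(C)(C)[Si](C)(C)O[C@H]1C[C@H](O)/C(C)=C/[C@@H](OC(=O)/C(C)=C/C)[C@@H](C(CO[Si](C)(C)C(C)(C)C)=C)[C@H](O[Si](C)(C)C(C)(C)C)/C=C1/C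
F7 | step 13 | (8R,9E)-8-hydroperoxy-4,9-dien-3-one from 25 | O=C1C[C@H](OCc2ccc(OC)cc2)/C(C)=C/[C@@H](OO)[C@@H](C(CO[Si](C)(C)C(C)(C)C)=C)[C@H](O[Si](C)(C)C(C)(C)C)/C=C1/C
F8 | step 13 | (8R,9E)-8-hydroxy-4,9-dien-3-one | O=C1C[C@H](OCc2ccc(OC)cc2)/C(C)=C/[C@@H](O)[C@@H](C(CO[Si](C)(C)C(C)(C)C)=C)[C@H](O[Si](C)(C)C(C)(C)C)/C=C1/C
F9 | step 13 | tiglate of F8 | O=C1C[C@H](OCc2ccc(OC)cc2)/C(C)=C/[C@@H](OC(=O)/C(C)=C/C)[C@@H](C(CO[Si](C)(C)C(C)(C)C)=C)[C@H](O[Si](C)(C)C(C)(C)C)/C=C1/C
F10 | step 13 | (3S)-alcohol from F9 (30 without its C3 silyl group) | O[C@H]1C[C@H](OCc2ccc(OC)cc2)/C(C)=C/[C@@H](OC(=O)/C(C)=C/C)[C@@H](C(CO[Si](C)(C)C(C)(C)C)=C)[C@H](O[Si](C)(C)C(C)(C)C)/C=C1/C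
F11 | step 11 | 6-allyl analogue of 22 | O[C@@]1(/C=C\OCc2ccc(OC)cc2)C(C)=C[C@@H](O[Si](C)(C)C(C)(C)C)[C@H](C(CO[Si](C)(C)C(C)(C)C)=C)[C@H]1CC=C
F0 | step 8 | none | none
F12 | step 14 | (3R)-epimer of 27 | O[C@@H]1C[C@H](OCc2ccc(OC)cc2)[C@H](C)[C@@H]3O[C@H]3[C@@H](C(CO[Si](C)(C)C(C)(C)C)=C)[C@H](O[Si](C)(C)C(C)(C)C)/C=C1/C
F13 | step 14 | (3S)-4-nitrobenzoate of 27 | O=C(O[C@H]1C[C@H](OCc2ccc(OC)cc2)[C@H](C)[C@@H]3O[C@H]3[C@@H](C(CO[Si](C)(C)C(C)(C)C)=C)[C@H](O[Si](C)(C)C(C)(C)C)/C=C1/C)c1ccc([N+](=O)[O-])cc1
A1 | alternative 1 | macrocyclic 3Z,5Z,9E-triene acid with C1 silyl ether and C8 tiglate | C=C(C(=O)O)[C@H]1/C=C\C(C)=C/C[C@H](O[Si](C)(C)C(C)(C)C)/C(C)=C/[C@H]1OC(=O)/C(C)=C/C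
A2 | alternative 1 | target as its C1 tert-butyldimethylsilyl ether | C=C1C(=O)O[C@@H]2/C=C(/C)[C@@H](OC(C)=O)C[C@H](O[Si](C)(C)C(C)(C)C)/C(C)=C/[C@@H](OC(=O)/C(C)=C/C)[C@@H]12
A3 | alternative 2 | eleven-membered sulfone (sulfur between C4 and C5, either C4 epimer) | C=C(COCc2ccc(OC)cc2)[C@H]1[C@H](OCc2ccc(OC)cc2)CS(=O)(=O)C(C)[C@@H](O[Si](C)(C)C(C)(C)C)C[C@H](O[Si](C(C)C)(C(C)C)C(C)C)/C(C)=C/[C@H]1O[Si](CC)(CC)CC
A4 | alternative 2 | protected ten-membered 4Z,9E-diene | C=C(COCc2ccc(OC)cc2)[C@H]1[C@H](OCc2ccc(OC)cc2)/C=C(/C)[C@@H](O[Si](C)(C)C(C)(C)C)C[C@H](O[Si](C(C)C)(C(C)C)C(C)C)/C(C)=C/[C@H]1O[Si](CC)(CC)CC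
A5 | alternative 3 | seco C3 aldehyde with Z alkenyl iodide at C4 | C=C1C(=O)O[C@H](/C=C(/C)I)[C@H]1[C@H](OC(=O)/C(C)=C/C)/C=C(\C)[C@@H](O[Si](C)(C)C(C)(C)C)CC=O
A6 | alternative 3 | target skeleton with free C3 hydroxyl and C1 silyl ether | C=C1C(=O)O[C@@H]2/C=C(/C)[C@@H](O)C[C@H](O[Si](C)(C)C(C)(C)C)/C(C)=C/[C@@H](OC(=O)/C(C)=C/C)[C@@H]12
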